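**Assumption:** the SMILES is read as (4R,5R,9S,10R)-15-acetoxylabda-8(17),13E-dien-18-oic acid (trans-decalin, equatorial 4α-CO2H, axial 4β-CH3, 9β side chain, labdane numbering).

## Retrosynthetic overview

- Target acid ⇐ C18 primary alcohol by oxidation only; the side-chain acetate is already in place.
- C18 alcohol ⇐ 3β,18-diol by radical excision of the 3-oxygen through a cyclic thionocarbonate.
- 3β,18-diol ⇐ acyclic (2S,3S)-epoxy alcohol by one cationic chair–chair cascade: ring A closes first (C4–C5), then ring B (C9–C10), and loss of a C17 proton gives the 8(17)-alkene; all ring stereocentres are set here.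
- Epoxy alcohol ⇐ ω-(E)-hydroxygeranylgeranyl acetate (Sharpless epoxidation) ⇐ geranylgeranyl acetate (SeO2) ⇐ all-E-geranylgeraniol.

## Route

Step 1
Reactants: 1 (2E,6E,10E)-geranylgeraniol
Product: 2 (2E,6E,10E)-geranylgeranyl acetate
Conditions: Ac2O, pyridine, DMAP (cat.), CH2Cl2, 0 °C → rt
Reagents that add atoms: acetic anhydride, CC(=O)OC(C)=O
Why: DMAP-catalysed acylation of the primary allylic alcohol (esterification) installs the final C15 acetate, which also protects and deactivates the 2-alkene; no stereocentre is formed.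

Step 2
Reactants: 2 (2E,6E,10E)-geranylgeranyl acetate
Product: 3 (2E,6E,10E,14E)-16-hydroxy-3,7,11,15-tetramethylhexadeca-2,6,10,14-tetraen-1-yl acetate
Conditions: SeO2 (0.1 equiv), t-BuOOH (2 equiv), salicylic acid (0.1 equiv), CH2Cl2, 0 °C → rt, stopped at partial conversion, 2 recycled
Reagents that add atoms: tert-butyl hydroperoxide, CC(C)(C)OO
Why: SeO2/t-BuOOH allylic oxidation (ene reaction then [2,3]-sigmatropic shift) attacks the least hindered terminal isopropylidene and oxidises only the methyl trans to the chain, so the future C18 oxygen is placed on the (E)-substituent; the allylic-acetate alkene is deactivated.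

Step 3
Reactants: 3 (2E,6E,10E,14E)-16-hydroxy-3,7,11,15-tetramethylhexadeca-2,6,10,14-tetraen-1-yl acetate
Product: 4 (2E,6E,10E)-13-[(2S,3S)-3-(hydroxymethyl)-3-methyloxiran-2-yl]-3,7,11-trimethyltrideca-2,6,10-trien-1-yl acetate
Conditions: Ti(OiPr)4 (10 mol %), L-(+)-diethyl tartrate (12 mol %), t-BuOOH, 4 Å MS, CH2Cl2, –20 °C
Reagents that add atoms: tert-butyl hydroperoxide, CC(C)(C)OO
Why: Sharpless asymmetric epoxidation touches only the allylic-alcohol alkene, and the L-(+)-tartrate catalyst delivers oxygen to the face that gives the (2S,3S)-epoxy alcohol (typically ≥ 93% ee, upgradable by crystallisation of 5), fixing the future C3 and C4.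

Step 4
Reactants: 4 (2E,6E,10E)-13-[(2S,3S)-3-(hydroxymethyl)-3-methyloxiran-2-yl]-3,7,11-trimethyltrideca-2,6,10-trien-1-yl acetate
Product: 5 (3S,4R,5R,9S,10R)-3,18-dihydroxylabda-8(17),13E-dien-15-yl acetate
Conditions: MeAlCl2 (3.2 equiv), CH2Cl2, –94 → –78 °C; then aq. potassium sodium tartrate
Reagents that add atoms: none
Why: Proposed new method: MeAlCl2 bound to the oxirane and the neighbouring C18 oxygen ionises the tertiary C4–O bond while the 5(10)-alkene attacks C4 anti to oxygen, and the all-E chain folded chair–chair closes ring A then ring B, so the (E)-CH2O group becomes the equatorial 18-CH2OH (4R), the retained oxygen becomes 3β-OH (3S), the ring fusion is trans (5R,10R) and the side chain is equatorial (9S); the C8 cation is quenched irreversibly by loss of an accessible C17 proton to the methylaluminate (8(17)-alkene), and the aluminium-complexed allylic acetate keeps the 13-alkene out of the cascade; the closest known reaction type is the MeAlCl2-promoted epoxide-initiated cation–olefin polycyclisation of protected 2,3-oxidopolyprenes, extended here to a free, ω-oxidised epoxy alcohol with no terminating group.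

Step 5
Reactants: 5 (3S,4R,5R,9S,10R)-3,18-dihydroxylabda-8(17),13E-dien-15-yl acetate
Product: 8 (4R,5R,9S,10R)-18-hydroxylabda-8(17),13E-dien-15-yl acetate, via cyclic thionocarbonate 6 (not isolated), via stannyl thiocarbonate 7 (not isolated)
Conditions: 1,1'-thiocarbonyldiimidazole, DMAP (cat.), toluene, 80 °C; then Bu3SnH, AIBN (cat.), 110 °C; aq. KF work-up
Reagents that add atoms: none
Why: The gauche 3β-OH/18-OH pair closes to a six-membered cyclic thionocarbonate, and Barton-type radical deoxygenation (Bu3Sn• adds to C=S, then β-scission) breaks the secondary C3–O bond in preference to the primary neopentyl C18–O bond; the C3 radical takes H from Bu3SnH and the S-stannyl thiocarbonate left on O18 loses COS on fluoride work-up, so C3 becomes CH2 without touching C4, C5, C9 or C10.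

Step 6
Reactants: 8 (4R,5R,9S,10R)-18-hydroxylabda-8(17),13E-dien-15-yl acetate
Product: 10 (4R,5R,9S,10R)-15-acetoxylabda-8(17),13E-dien-18-oic acid, via aldehyde 9 (not isolated)
Conditions: AZADO (5 mol %), PhI(OAc)2, CH2Cl2, rt; then NaClO2, NaH2PO4, 2-methyl-2-butene, t-BuOH/H2O, rt
Reagents that add atoms: sodium chlorite, [Na+].[O-]Cl=O
Why: Nitroxyl-catalysed oxidation of the hindered primary alcohol to the non-enolisable aldehyde, followed in the same flask by Pinnick chlorite oxidation, gives the acid; C4 is quaternary so nothing can epimerise, and 2-methyl-2-butene protects the two alkenes from HOCl while the acetate is untouched.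

## Compound list

1 | (2E,6E,10E)-geranylgeraniol [(2E,6E,10E)-3,7,11,15-tetramethylhexadeca-2,6,10,14-tetraen-1-ol] | CC(C)=CCC/C(C)=C/CC/C(C)=C/CC/C(C)=C/CO | starting material
2 | (2E,6E,10E)-geranylgeranyl acetate | CC(C)=CCC/C(C)=C/CC/C(C)=C/CC/C(C)=C/COC(C)=O | intermediate
3 | (2E,6E,10E,14E)-16-hydroxy-3,7,11,15-tetramethylhexadeca-2,6,10,14-tetraen-1-yl acetate | OC/C(C)=C/CC/C(C)=C/CC/C(C)=C/CC/C(C)=C/COC(C)=O | intermediate
4 | (2E,6E,10E)-13-[(2S,3S)-3-(hydroxymethyl)-3-methyloxiran-2-yl]-3,7,11-trimethyltrideca-2,6,10-trien-1-yl acetate | OC[C@]1(C)O[C@H]1CC/C(C)=C/CC/C(C)=C/CC/C(C)=C/COC(C)=O | intermediate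
5 | (3S,4R,5R,9S,10R)-3,18-dihydroxylabda-8(17),13E-dien-15-yl acetate (3β-OH, 4α-CH2OH, 4β-CH3, 5α-H, 10β-CH3, 9α-H) | C=C1CC[C@@H]2[C@](C)(CC[C@H](O)[C@@]2(C)CO)[C@H]1CC/C(C)=C/COC(C)=O | intermediate
6 | cyclic 3β,18-thionocarbonate (1,3-dioxane-2-thione) of 5 | C=C1CC[C@@H]2[C@](C)(CC[C@@H]3OC(=S)OC[C@@]23C)[C@H]1CC/C(C)=C/COC(C)=O | intermediate (not isolated)
7 | 18-O-[(tributylstannylsulfanyl)carbonyl] derivative of 8 | C=C1CC[C@@H]2[C@](C)(CCC[C@@]2(C)COC(=O)S[Sn](CCCC)(CCCC)CCCC)[C@H]1CC/C(C)=C/COC(C)=O | intermediate (not isolated)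
8 | (4R,5R,9S,10R)-18-hydroxylabda-8(17),13E-dien-15-yl acetate | C=C1CC[C@@H]2[C@](C)(CCC[C@@]2(C)CO)[C@H]1CC/C(C)=C/COC(C)=O | intermediate
9 | (4R,5R,9S,10R)-18-oxolabda-8(17),13E-dien-15-yl acetate | C=C1CC[C@@H]2[C@](C)(CCC[C@@]2(C)C=O)[C@H]1CC/C(C)=C/COC(C)=O | intermediate (not isolated)
10 | (4R,5R,9S,10R)-15-acetoxylabda-8(17),13E-dien-18-oic acid | C=C1CC[C@@H]2[C@](C)(CCC[C@@]2(C)C(=O)O)[C@H]1CC/C(C)=C/COC(C)=O | target

## Step count and risks

Total step count: 6. Longest linear sequence: 6 (1 → 2 → 3 → 4 → 5 → 8 → 10).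

**Step 4 (key bicyclisation).** The C8 cation may give 7-ene and 8-ene isomers beside the 8(17)-alkene. A hydride shift from C18 to C4 (semipinacol, giving a β-hydroxy aldehyde) and some third ring closure are also possible. The fallback replaces direct deprotonation by hydration and a stereoelectronically controlled dehydration; it sets out from 4 and comes back at 6. The cascade is run under water-capture conditions (BF3·OEt2, wet nitromethane, –25 °C), so that water adds to the C8 cation from the open α-face and gives the equatorial tertiary alcohol, 3β,8α,18-trihydroxylabd-13E-en-15-yl acetate F1. Thiocarbonyldiimidazole then closes only the 3,18-diol (the tertiary hydroxyl does not react) to the 8α-hydroxy cyclic thionocarbonate F2. POCl3/pyridine dehydrates F2 by anti-elimination: for an equatorial 8α leaving group only the C17 hydrogens can be antiperiplanar, so the 8(17)-alkene forms and this is compound 6, which is isolated and reduced with Bu3SnH as in the second half of step 5.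

**Step 5 (telescoped deoxygenation).** Scission may be incomplete or go the wrong way, the stannyl thiocarbonate may not cleave cleanly, and tin radicals are generated near two alkenes. The fallback removes the 3-oxygen through the ketone instead of a C–O radical scission; it sets out from 5 and comes back at 8. TBSCl/imidazole silylates only the primary hydroxyl to give the 18-O-TBS ether F3. Dess–Martin oxidation gives the 3-ketone F4, and TsNHNH2 gives the tosylhydrazone F5. Catecholborane followed by NaOAc reduces F5 to the 3-deoxy silyl ether F6, and buffered TBAF returns 8.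

**Step 2 (SeO2 oxidation).** Conversion is modest, over-oxidation to the enal occurs, and other allylic positions may react. The fallback builds the (E)-allylic alcohol by cleavage and olefination; it sets out from 2 and comes back at 3. NBS in aqueous THF gives the terminal bromohydrin F7 selectively, and DBU closes it to the terminal epoxide F8. HIO4 cleaves F8 to the trisnor aldehyde F9. Wittig reaction with Ph3P=C(CH3)CHO gives the (E)-enal F10, and NaBH4/CeCl3 reduces it to 3.

## Further compounds

F1 | step 4 | (3S,4R,5R,8R,9R,10S)-3β,8α,18-trihydroxylabd-13E-en-15-yl acetate | C[C@@]1(O)CC[C@@H]2[C@](C)(CC[C@H](O)[C@@]2(C)CO)[C@H]1CC/C(C)=C/COC(C)=O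
F2 | step 4 | cyclic 3β,18-thionocarbonate of F1 (8α-OH free) | C[C@@]1(O)CC[C@@H]2[C@](C)(CC[C@@H]3OC(=S)OC[C@@]23C)[C@H]1CC/C(C)=C/COC(C)=O
F3 | step 5 | 18-O-tert-butyldimethylsilyl ether of 5 | C=C1CC[C@@H]2[C@](C)(CC[C@H](O)[C@@]2(C)CO[Si](C)(C)C(C)(C)C)[C@H]1CC/C(C)=C/COC(C)=O
F4 | step 5 | 18-(tert-butyldimethylsilyloxy)-3-oxolabda-8(17),13E-dien-15-yl acetate | C=C1CC[C@@H]2[C@](C)(CCC(=O)[C@@]2(C)CO[Si](C)(C)C(C)(C)C)[C@H]1CC/C(C)=C/COC(C)=O
F5 | step 5 | tosylhydrazone of F4 | C=C1CC[C@@H]2[C@](C)(CCC(=NNS(=O)(=O)c3ccc(C)cc3)[C@@]2(C)CO[Si](C)(C)C(C)(C)C)[C@H]1CC/C(C)=C/COC(C)=O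
F6 | step 5 | 18-(tert-butyldimethylsilyloxy)labda-8(17),13E-dien-15-yl acetate | C=C1CC[C@@H]2[C@](C)(CCC[C@@]2(C)CO[Si](C)(C)C(C)(C)C)[C@H]1CC/C(C)=C/COC(C)=O
F7 | step 2 | (2E,6E,10E)-14-bromo-15-hydroxy-3,7,11,15-tetramethylhexadeca-2,6,10-trien-1-yl acetate (racemic) | CC(C)(O)C(Br)CC/C(C)=C/CC/C(C)=C/CC/C(C)=C/COC(C)=O
F8 | step 2 | (2E,6E,10E)-14,15-epoxy-3,7,11,15-tetramethylhexadeca-2,6,10-trien-1-yl acetate (racemic) | CC1(C)OC1CC/C(C)=C/CC/C(C)=C/CC/C(C)=C/COC(C)=O
F9 | step 2 | (2E,6E,10E)-3,7,11-trimethyl-14-oxotetradeca-2,6,10-trien-1-yl acetate | O=CCC/C(C)=C/CC/C(C)=C/CC/C(C)=C/COC(C)=O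
F10 | step 2 | (2E,6E,10E,14E)-3,7,11,15-tetramethyl-16-oxohexadeca-2,6,10,14-tetraen-1-yl acetate | O=C/C(C)=C/CC/C(C)=C/CC/C(C)=C/CC/C(C)=C/COC(C)=O
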